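Numbering: C1 bears the guaiacyl ring, C2 and C3 bear the CH2OH carbons C9 and C10, C4 is the ring CH2; ring A is C4a, C5(H), C6(OMe), C7(OH), C8(OH), C8a. Everything rests on making the C4–C4a bond last. Since C8 is oxygenated, C4a is the single open site flanking C8a, and C4 hangs on C3, which also holds C10; with C3 as the α-carbon of an acrylate whose methylene is C4, a radical generated at C4a can attack C4. That one operation closes ring B (6-endo), forges C4–C4a and sets C3 by hydrogen transfer. Its precursor is an aryl bromide with C1 and C2 already set, a ketal-protected ring A and benzyl ethers elsewhere.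

Key step: step 11

Assumption: in step 6 the (1R,4R) antipode of the diene is taken to deliver the aryl group to the Re face of C1; if the sense is the opposite, the (1S,4S) antipode is used under the same conditions (C1 epimers are separable diastereomers either way).

Step 1
Reactants: 1 5-bromo-1,2,3-trimethoxybenzene
Product: 2 6-bromo-2,3,4-trimethoxybenzaldehyde
Conditions: Cl2CHOMe, TiCl4, CH2Cl2, −10 to 20 °C; then H2O
Reagents that add atoms: dichloromethyl methyl ether, COC(Cl)Cl; water, O
Why: Rieche formylation (Friedel–Crafts attack of the TiCl4-activated chloro ether followed by hydrolysis) can enter only at one of the two equivalent free positions of the symmetric arene, each ortho and para to a methoxy group, so the formyl carbon (future C1) lands next to bromine (future C4a) without any regiochemical choice.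

Step 2
Reactants: 2 6-bromo-2,3,4-trimethoxybenzaldehyde
Product: 3 6-bromo-2,3-dihydroxy-4-methoxybenzaldehyde
Conditions: BCl3 (3 equiv), CH2Cl2, −10 to 20 °C; then H2O
Reagents that add atoms: none
Why: Chelation-directed ether cleavage by BCl3 removes the methyl group ortho to the aldehyde and then, through the aryloxyboron chloride so formed, the adjacent one, whereas the methoxy group para to the aldehyde (future C6–OMe) is out of reach, the selectivity known for 2,3,4-trimethoxybenzaldehydes.

Step 3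
Reactants: 3 6-bromo-2,3-dihydroxy-4-methoxybenzaldehyde
Product: 4 5-bromo-7-methoxy-2,2-diphenyl-1,3-benzodioxole-4-carbaldehyde
Conditions: Ph2CCl2 (1.5 equiv), Ph2O, 175 °C, N2 stream
Reagents that add atoms: dichlorodiphenylmethane, ClC(Cl)(c1ccccc1)c1ccccc1
Why: Ketalisation of the catechol with the geminal dichloride (two substitutions through the chlorodiphenylmethyl cation, driven by loss of HCl) gives a benzodioxole that ties the C8 oxygen back from the future C1, withstands base, hydride and tin radicals, and falls to the same hydrogenolysis as the benzyl ethers, which saves a separate acidic deprotection of an air-sensitive catechol.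

Step 4
Reactants: 4 5-bromo-7-methoxy-2,2-diphenyl-1,3-benzodioxole-4-carbaldehyde; 5 malonic acid
Product: 6 (E)-3-(5-bromo-7-methoxy-2,2-diphenyl-1,3-benzodioxol-4-yl)acrylic acid
Conditions: pyridine, piperidine (cat.), 95 °C
Reagents that add atoms: none
Why: Knoevenagel–Doebner condensation with decarboxylation in pyridine gives the (E)-acrylic acid directly, the trans geometry arising in the decarboxylative elimination, and it is known to tolerate benzaldehydes with two ortho substituents.

Step 5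
Reactants: 6 (E)-3-(5-bromo-7-methoxy-2,2-diphenyl-1,3-benzodioxol-4-yl)acrylic acid; 7 (S)-4-isopropyl-2-oxazolidinone
Product: 9 (S)-3-[(E)-3-(5-bromo-7-methoxy-2,2-diphenyl-1,3-benzodioxol-4-yl)acryloyl]-4-isopropyloxazolidin-2-one, via mixed pivalic anhydride 8 (not isolated)
Conditions: t-BuCOCl, Et3N, THF, −20 °C; then 7, LiCl, −20 to 20 °C
Reagents that add atoms: none
Why: The mixed pivalic anhydride acylates the oxazolidinone nitrogen under LiCl–Et3N activation, attack going to the acryloyl carbonyl because the pivaloyl carbonyl is shielded by its tert-butyl group, and the (E)-alkene is untouched.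

Step 6
Reactants: 9 (S)-3-[(E)-3-(5-bromo-7-methoxy-2,2-diphenyl-1,3-benzodioxol-4-yl)acryloyl]-4-isopropyloxazolidin-2-one; 10 (4-benzyloxy-3-methoxyphenyl)boronic acid
Product: 11 (S)-3-[(S)-3-(4-benzyloxy-3-methoxyphenyl)-3-(5-bromo-7-methoxy-2,2-diphenyl-1,3-benzodioxol-4-yl)propanoyl]-4-isopropyloxazolidin-2-one
Conditions: [RhCl(C2H4)2]2 (2.5 mol%), (1R,4R)-2,5-diphenylbicyclo[2.2.2]octa-2,5-diene (5.5 mol%), 10 (2.5 equiv), K3PO4 (0.5 equiv), dioxane–H2O 10:1, 40 °C
Reagents that add atoms: none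
Why: Hayashi–Miyaura conjugate arylation (aryl transfer from boron to monovalent rhodium, insertion of the enoyl C=C bond into the Rh–aryl bond, protonolysis of the rhodium enolate) is steered by the chiral diene to the Re face of C1 and so sets (S)-C1, while the auxiliary turns any C1 epimer into a separable diastereomer, the phosphate base spares the imide, and the aryl bromide is inert toward monovalent rhodium at this temperature.

Step 7
Reactants: 11 (S)-3-[(S)-3-(4-benzyloxy-3-methoxyphenyl)-3-(5-bromo-7-methoxy-2,2-diphenyl-1,3-benzodioxol-4-yl)propanoyl]-4-isopropyloxazolidin-2-one; 12 tert-butyl bromoacetate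
Product: 14 tert-butyl (3S,4S)-4-(4-benzyloxy-3-methoxyphenyl)-4-(5-bromo-7-methoxy-2,2-diphenyl-1,3-benzodioxol-4-yl)-3-[(S)-4-isopropyl-2-oxooxazolidine-3-carbonyl]butanoate, via sodium Z-enolate 13 (not isolated)
Conditions: NaN(SiMe3)2, THF, −78 °C; then 12, −78 to −40 °C
Reagents that add atoms: none
Why: Evans alkylation: the chelated sodium Z-enolate is attacked by the reactive α-bromo ester on the face opposite the isopropyl group of the auxiliary, which sets C2 as (S) in 14 (the arrangement that becomes (2R), trans to the C1 aryl group, in the tetralin), the auxiliary overriding the influence of the neighbouring C1 centre.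

Step 8
Reactants: 14 tert-butyl (3S,4S)-4-(4-benzyloxy-3-methoxyphenyl)-4-(5-bromo-7-methoxy-2,2-diphenyl-1,3-benzodioxol-4-yl)-3-[(S)-4-isopropyl-2-oxooxazolidine-3-carbonyl]butanoate
Product: 15 tert-butyl (3S,4S)-4-(4-benzyloxy-3-methoxyphenyl)-4-(5-bromo-7-methoxy-2,2-diphenyl-1,3-benzodioxol-4-yl)-3-(hydroxymethyl)butanoate
Conditions: LiBH4, H2O (1 equiv), THF–Et2O, 0 °C; aq NH4Cl
Reagents that add atoms: none
Why: LiBH4 reduces the activated imide carbonyl far faster than the tert-butyl ester, releasing the auxiliary and C9 as a primary alcohol without affecting C1 or C2, and the cold, buffered work-up keeps the γ-hydroxy ester from closing to the lactone.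

Step 9
Reactants: 15 tert-butyl (3S,4S)-4-(4-benzyloxy-3-methoxyphenyl)-4-(5-bromo-7-methoxy-2,2-diphenyl-1,3-benzodioxol-4-yl)-3-(hydroxymethyl)butanoate
Product: 16 tert-butyl (3S,4S)-4-(4-benzyloxy-3-methoxyphenyl)-3-(benzyloxymethyl)-4-(5-bromo-7-methoxy-2,2-diphenyl-1,3-benzodioxol-4-yl)butanoate
Conditions: BnBr, Ag2O, CH2Cl2, 20 °C, dark
Reagents that add atoms: benzyl bromide, BrCc1ccccc1
Why: Silver-oxide-mediated Williamson benzylation needs no free alkoxide, so the γ-hydroxy tert-butyl ester is etherified at C9–O under conditions where it would lactonise with NaH, and no stereocentre is involved.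

Step 10
Reactants: 16 tert-butyl (3S,4S)-4-(4-benzyloxy-3-methoxyphenyl)-3-(benzyloxymethyl)-4-(5-bromo-7-methoxy-2,2-diphenyl-1,3-benzodioxol-4-yl)butanoate
Product: 20 tert-butyl (3R,4S)-4-(4-benzyloxy-3-methoxyphenyl)-3-(benzyloxymethyl)-4-(5-bromo-7-methoxy-2,2-diphenyl-1,3-benzodioxol-4-yl)-2-methylenebutanoate, via lithium enolate 17 (not isolated), via Mannich base 18 (not isolated), via ammonium iodide 19 (not isolated)
Conditions: LiN(i-Pr)2, THF, −78 °C; CH2=NMe2+ I−, −78 to 20 °C; MeI, MeOH, 20 °C; aq NaHCO3, CH2Cl2, 20 °C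
Reagents that add atoms: N,N-dimethylmethyleneiminium iodide, C=[N+](C)C.[I-]
Why: Ester α-methylenation by enolate Mannich reaction, N-methylation and base-induced β-elimination of trimethylamine installs C4 on C3; only the C3 methylene is enolised by the amide base, C2 and C1 are not acidic in 16, and the bicarbonate elimination is too mild to shift the new double bond toward C2.

Step 11
Reactants: 20 tert-butyl (3R,4S)-4-(4-benzyloxy-3-methoxyphenyl)-3-(benzyloxymethyl)-4-(5-bromo-7-methoxy-2,2-diphenyl-1,3-benzodioxol-4-yl)-2-methylenebutanoate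
Product: 21 tert-butyl (1S,2R,3R)-1-(4-benzyloxy-3-methoxyphenyl)-2-(benzyloxymethyl)-6-methoxy-7,8-(diphenylmethylenedioxy)-1,2,3,4-tetrahydronaphthalene-3-carboxylate (numbering of the first paragraph)
Conditions: Bu3SnH (1.3 equiv, added over 2 h), AIBN (0.15 equiv), PhH (0.01 M), 80 °C
Reagents that add atoms: none
Why: Bu3Sn• (from Bu3SnH and AIBN) abstracts bromine from C4a, and the σ-aryl radical adds to C4, the unsubstituted terminus of the α-methylene ester, forming the C4–C4a bond and closing ring B in the 6-endo-trig mode before Bu3SnH reduces the resulting C3 radical; the closest known reaction type is the tin-hydride-mediated 6-endo cyclisation of aryl radicals onto 2-substituted acrylates. The 6-endo mode is secured by the acceptor: C3 is fully substituted and bears the ester, so 5-exo attack there is hindered and polarity-mismatched, whereas attack at C4 gives a tertiary ester-stabilised radical, and a 5-exo radical would in any case be funnelled to the same C3 radical by a neophyl-type 1,2-aryl shift. The new stereocentre C3 is controlled by the C1 aryl group: hydrogen is delivered to the planar C3 radical on the ring face anti to that aryl group (axial delivery in the half-chair with the C1 and C2 substituents equatorial), which puts the ester trans to the C2 arm and gives (3R). Because the ketal ties the C8 oxygen back from C1, this half-chair is not destabilised by peri strain, and the trans,trans ester should also be the more stable C3 epimer. The hydride is held near 0.01 M, low enough for cyclisation to outrun direct reduction of the aryl radical and 1,5-hydrogen transfer from C2–H, yet high enough to trap the C3 radical before β-scission of the C1–C2 bond to a diarylmethyl radical could scramble C1 and C2. Bromine can only sit at C4a because C8 is oxygenated, so ring A poses no regiochemical question.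

Step 12
Reactants: 21 tert-butyl (1S,2R,3R)-1-(4-benzyloxy-3-methoxyphenyl)-2-(benzyloxymethyl)-6-methoxy-7,8-(diphenylmethylenedioxy)-1,2,3,4-tetrahydronaphthalene-3-carboxylate
Product: 22 [(1S,2R,3R)-1-(4-benzyloxy-3-methoxyphenyl)-2-(benzyloxymethyl)-6-methoxy-7,8-(diphenylmethylenedioxy)-1,2,3,4-tetrahydronaphthalen-3-yl]methanol
Conditions: LiAlH4, THF, 0 to 20 °C
Reagents that add atoms: none
Why: LiAlH4 reduces the tert-butyl ester to the primary alcohol C10 without passing through an enolate, so C3 keeps its configuration, and the benzyl ethers and the ketal are inert to hydride.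

Step 13
Reactants: 22 [(1S,2R,3R)-1-(4-benzyloxy-3-methoxyphenyl)-2-(benzyloxymethyl)-6-methoxy-7,8-(diphenylmethylenedioxy)-1,2,3,4-tetrahydronaphthalen-3-yl]methanol
Product: 23 (1S,2R,3R)-1-(4-hydroxy-3-methoxyphenyl)-2,3-bis(hydroxymethyl)-6-methoxy-1,2,3,4-tetrahydronaphthalene-7,8-diol (CNP0219328.1)
Conditions: H2 (1 atm), Pd(OH)2/C, EtOAc–MeOH, 20 °C
Reagents that add atoms: none
Why: Catalytic hydrogenolysis cleaves all benzylic C–O bonds in one operation, the two benzyl ethers to toluene and the diphenylmethylene ketal to diphenylmethane, under neutral reducing conditions that protect the oxidation-prone catechol, and no stereocentre bears a hydrogenolysable bond.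

Compound list
1 | 5-bromo-1,2,3-trimethoxybenzene | COc1cc(Br)cc(OC)c1OC | starting material
2 | 6-bromo-2,3,4-trimethoxybenzaldehyde | COc1cc(Br)c(C=O)c(OC)c1OC | intermediate
3 | 6-bromo-2,3-dihydroxy-4-methoxybenzaldehyde | COc1cc(Br)c(C=O)c(O)c1O | intermediate
4 | 5-bromo-7-methoxy-2,2-diphenyl-1,3-benzodioxole-4-carbaldehyde | COc1cc(Br)c(C=O)c2OC(c3ccccc3)(c3ccccc3)Oc12 | intermediate
5 | malonic acid | OC(=O)CC(=O)O | starting material
6 | (E)-3-(5-bromo-7-methoxy-2,2-diphenyl-1,3-benzodioxol-4-yl)acrylic acid | COc1cc(Br)c(/C=C/C(=O)O)c2OC(c3ccccc3)(c3ccccc3)Oc12 | intermediate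
7 | (S)-4-isopropyl-2-oxazolidinone | CC(C)[C@H]1COC(=O)N1 | starting material
8 | mixed pivalic anhydride of 6 | COc1cc(Br)c(/C=C/C(=O)OC(=O)C(C)(C)C)c2OC(c3ccccc3)(c3ccccc3)Oc12 | intermediate
9 | (S)-3-[(E)-3-(5-bromo-7-methoxy-2,2-diphenyl-1,3-benzodioxol-4-yl)acryloyl]-4-isopropyloxazolidin-2-one | COc1cc(Br)c(/C=C/C(=O)N3[C@@H](C(C)C)COC3=O)c2OC(c4ccccc4)(c4ccccc4)Oc12 | intermediate
10 | (4-benzyloxy-3-methoxyphenyl)boronic acid | COc1cc(B(O)O)ccc1OCc1ccccc1 | starting material
11 | (S)-3-[(S)-3-(4-benzyloxy-3-methoxyphenyl)-3-(5-bromo-7-methoxy-2,2-diphenyl-1,3-benzodioxol-4-yl)propanoyl]-4-isopropyloxazolidin-2-one | COc1cc([C@H](CC(=O)N2[C@@H](C(C)C)COC2=O)c2c(Br)cc(OC)c3OC(c4ccccc4)(c4ccccc4)Oc23)ccc1OCc1ccccc1 | intermediate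
12 | tert-butyl bromoacetate | CC(C)(C)OC(=O)CBr | starting material
13 | sodium (Z)-enolate of 11 | [Na+].[O-]/C(=C\[C@@H](c1ccc(OCc2ccccc2)c(OC)c1)c1c(Br)cc(OC)c2OC(c3ccccc3)(c3ccccc3)Oc12)N1[C@@H](C(C)C)COC1=O | intermediate
14 | tert-butyl (3S,4S)-4-(4-benzyloxy-3-methoxyphenyl)-4-(5-bromo-7-methoxy-2,2-diphenyl-1,3-benzodioxol-4-yl)-3-[(S)-4-isopropyl-2-oxooxazolidine-3-carbonyl]butanoate | COc1cc([C@H]([C@H](CC(=O)OC(C)(C)C)C(=O)N2[C@@H](C(C)C)COC2=O)c2c(Br)cc(OC)c3OC(c4ccccc4)(c4ccccc4)Oc23)ccc1OCc1ccccc1 | intermediate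
15 | tert-butyl (3S,4S)-4-(4-benzyloxy-3-methoxyphenyl)-4-(5-bromo-7-methoxy-2,2-diphenyl-1,3-benzodioxol-4-yl)-3-(hydroxymethyl)butanoate | COc1cc([C@H]([C@H](CC(=O)OC(C)(C)C)CO)c2c(Br)cc(OC)c3OC(c4ccccc4)(c4ccccc4)Oc23)ccc1OCc1ccccc1 | intermediate
16 | tert-butyl (3S,4S)-4-(4-benzyloxy-3-methoxyphenyl)-3-(benzyloxymethyl)-4-(5-bromo-7-methoxy-2,2-diphenyl-1,3-benzodioxol-4-yl)butanoate | COc1cc([C@H]([C@H](CC(=O)OC(C)(C)C)COCc2ccccc2)c2c(Br)cc(OC)c3OC(c4ccccc4)(c4ccccc4)Oc23)ccc1OCc1ccccc1 | intermediate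
17 | lithium enolate of 16 (oxide trans to C2) | [Li+].COc1cc([C@H]([C@@H](COCc2ccccc2)/C=C(/[O-])OC(C)(C)C)c2c(Br)cc(OC)c3OC(c4ccccc4)(c4ccccc4)Oc23)ccc1OCc1ccccc1 | intermediate
18 | Mannich base: tert-butyl (3R,4S)-4-(4-benzyloxy-3-methoxyphenyl)-3-(benzyloxymethyl)-4-(5-bromo-7-methoxy-2,2-diphenyl-1,3-benzodioxol-4-yl)-2-[(dimethylamino)methyl]butanoate (both C2 epimers of the butanoate) | COc1cc([C@H]([C@@H](COCc2ccccc2)C(CN(C)C)C(=O)OC(C)(C)C)c2c(Br)cc(OC)c3OC(c4ccccc4)(c4ccccc4)Oc23)ccc1OCc1ccccc1 | intermediate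
19 | trimethylammonium iodide of 18 | COc1cc([C@H]([C@@H](COCc2ccccc2)C(C[N+](C)(C)C)C(=O)OC(C)(C)C)c2c(Br)cc(OC)c3OC(c4ccccc4)(c4ccccc4)Oc23)ccc1OCc1ccccc1.[I-] | intermediate
20 | tert-butyl (3R,4S)-4-(4-benzyloxy-3-methoxyphenyl)-3-(benzyloxymethyl)-4-(5-bromo-7-methoxy-2,2-diphenyl-1,3-benzodioxol-4-yl)-2-methylenebutanoate | COc1cc([C@H]([C@@H](COCc2ccccc2)C(=C)C(=O)OC(C)(C)C)c2c(Br)cc(OC)c3OC(c4ccccc4)(c4ccccc4)Oc23)ccc1OCc1ccccc1 | intermediate
21 | tert-butyl (1S,2R,3R)-1-(4-benzyloxy-3-methoxyphenyl)-2-(benzyloxymethyl)-6-methoxy-7,8-(diphenylmethylenedioxy)-1,2,3,4-tetrahydronaphthalene-3-carboxylate | COc1cc([C@H]2c3c(cc(OC)c4OC(c5ccccc5)(c5ccccc5)Oc34)C[C@@H](C(=O)OC(C)(C)C)[C@@H]2COCc2ccccc2)ccc1OCc1ccccc1 | intermediate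
22 | [(1S,2R,3R)-1-(4-benzyloxy-3-methoxyphenyl)-2-(benzyloxymethyl)-6-methoxy-7,8-(diphenylmethylenedioxy)-1,2,3,4-tetrahydronaphthalen-3-yl]methanol | COc1cc([C@H]2c3c(cc(OC)c4OC(c5ccccc5)(c5ccccc5)Oc34)C[C@@H](CO)[C@@H]2COCc2ccccc2)ccc1OCc1ccccc1 | intermediate
23 | (1S,2R,3R)-1-(4-hydroxy-3-methoxyphenyl)-2,3-bis(hydroxymethyl)-6-methoxy-1,2,3,4-tetrahydronaphthalene-7,8-diol | COc1cc([C@H]2c3c(cc(OC)c(O)c3O)C[C@@H](CO)[C@@H]2CO)ccc1O | target

Total step count: 13. Longest linear sequence: 13 steps (from 1).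

Steps most likely to fail

Step 11 (key step). What may go wrong: hydrogen transfer to the aryl radical before ring closure, 1,5-hydrogen transfer from C2–H, 5-exo closure without rearrangement, or weak facial selectivity in the hydrogen transfer to C3. Fallback (anionic instead of radical closure, a Parham-type cyclisation): the route is left at 20. t-BuLi (2.1 equiv) in THF–Et2O at −100 °C exchanges bromine for lithium to give the aryllithium F1. F1 adds intramolecularly to C4 of the tert-butyl acrylate (6-endo-trig conjugate addition; the tert-butyl ester resists 1,2-addition) to give the cyclised lithium ester enolate F2. Protonation with 2,6-di-tert-butyl-4-methylphenol at −78 °C should favour the face anti to the C1 aryl group and give 21, where the route is rejoined. Any C3 epimer F3, from this protonation or from step 11 itself, would be equilibrated with KOt-Bu in t-BuOH–THF at 20 °C toward 21, since C3 is the only enolisable centre and the tert-butyl ester cannot be exchanged.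

Step 6. What may go wrong: slow insertion at a carbon flanked by bromine and the ketal oxygen, protodeboronation of 10 outrunning the addition, hydrolytic loss of the auxiliary, or insufficient facial selectivity. Fallback (auxiliary-controlled cuprate addition instead of catalyst control): the route is left at 6. Its mixed anhydride 8 acylates (R)-4-phenyl-2-oxazolidinone (LiCl, Et3N, THF) to give the enoyl imide F4. (4-Benzyloxy-3-methoxyphenyl)magnesium bromide F5 (from 1-benzyloxy-4-bromo-2-methoxybenzene and Mg in THF) with CuBr·SMe2 in THF at −40 to −15 °C adds to C1 of the magnesium-chelated s-cis enoyl imide on the face away from the phenyl group of the auxiliary, which is the Re face, to give the (S)-C1 imide F6. Because the phenyl auxiliary has the wrong sense for step 7, LiOH–H2O2 in THF–H2O at 0 °C removes it to give the acid F7. Its mixed pivalic anhydride F8 (t-BuCOCl, Et3N) acylates 7 (LiCl) to give 11, where the route is rejoined.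

Step 7. What may go wrong: slow C-alkylation, because the enolate face left open by the auxiliary is the one on which ring A lies in the rotamer with C1–H eclipsing the enolate oxygen, so that breakdown of the enolate (ketene formation with loss of the auxiliary) and erosion of facial selectivity compete. Fallback (slim allyl electrophile, C10 built by oxidation after C9 is protected): the route is left at 11. Enolate 13 and allyl iodide (−78 to −45 °C) give the allyl imide F9. LiBH4–H2O gives the alcohol F10. NaH, BnBr, Bu4NI in THF give the benzyl ether F11, without risk since no ester is present. OsO4 (cat.), NaIO4, 2,6-lutidine in dioxane–H2O cleave the alkene to the aldehyde F12. NaClO2, NaH2PO4, 2-methyl-2-butene in t-BuOH–H2O give the acid F13. tert-Butyl 2,2,2-trichloroacetimidate in CH2Cl2–cyclohexane gives 16, where the route is rejoined. This detour also bypasses the γ-hydroxy ester 15.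

Further compounds
F1 | step 11 | aryllithium from 20 (Li in place of Br at C4a) | COc1cc([C@H]([C@@H](COCc2ccccc2)C(=C)C(=O)OC(C)(C)C)c2c([Li])cc(OC)c3OC(c4ccccc4)(c4ccccc4)Oc23)ccc1OCc1ccccc1
F2 | step 11 | cyclised lithium ester enolate (C3=C10, enolate geometry not defined) | [Li+].COc1cc([C@H]2c3c(cc(OC)c4OC(c5ccccc5)(c5ccccc5)Oc34)CC(=C([O-])OC(C)(C)C)[C@@H]2COCc2ccccc2)ccc1OCc1ccccc1
F3 | step 11 | C3 epimer of 21, the (1S,2R,3S) ester | COc1cc([C@H]2c3c(cc(OC)c4OC(c5ccccc5)(c5ccccc5)Oc34)C[C@H](C(=O)OC(C)(C)C)[C@@H]2COCc2ccccc2)ccc1OCc1ccccc1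
F4 | step 6 | (R)-3-[(E)-3-(5-bromo-7-methoxy-2,2-diphenyl-1,3-benzodioxol-4-yl)acryloyl]-4-phenyloxazolidin-2-one | COc1cc(Br)c(/C=C/C(=O)N3[C@H](c4ccccc4)COC3=O)c2OC(c4ccccc4)(c4ccccc4)Oc12
F5 | step 6 | (4-benzyloxy-3-methoxyphenyl)magnesium bromide | COc1cc([Mg]Br)ccc1OCc1ccccc1
F6 | step 6 | (R)-3-[(S)-3-(4-benzyloxy-3-methoxyphenyl)-3-(5-bromo-7-methoxy-2,2-diphenyl-1,3-benzodioxol-4-yl)propanoyl]-4-phenyloxazolidin-2-one | COc1cc([C@H](CC(=O)N2[C@H](c3ccccc3)COC2=O)c2c(Br)cc(OC)c3OC(c4ccccc4)(c4ccccc4)Oc23)ccc1OCc1ccccc1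
F7 | step 6 | (S)-3-(4-benzyloxy-3-methoxyphenyl)-3-(5-bromo-7-methoxy-2,2-diphenyl-1,3-benzodioxol-4-yl)propanoic acid | COc1cc([C@H](CC(=O)O)c2c(Br)cc(OC)c3OC(c4ccccc4)(c4ccccc4)Oc23)ccc1OCc1ccccc1
F8 | step 6 | mixed pivalic anhydride of F7 | COc1cc([C@H](CC(=O)OC(=O)C(C)(C)C)c2c(Br)cc(OC)c3OC(c4ccccc4)(c4ccccc4)Oc23)ccc1OCc1ccccc1
F9 | step 7 | (S)-3-[(S)-2-[(S)-(4-benzyloxy-3-methoxyphenyl)(5-bromo-7-methoxy-2,2-diphenyl-1,3-benzodioxol-4-yl)methyl]pent-4-enoyl]-4-isopropyloxazolidin-2-one | COc1cc([C@H]([C@H](CC=C)C(=O)N2[C@@H](C(C)C)COC2=O)c2c(Br)cc(OC)c3OC(c4ccccc4)(c4ccccc4)Oc23)ccc1OCc1ccccc1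
F10 | step 7 | (S)-2-[(S)-(4-benzyloxy-3-methoxyphenyl)(5-bromo-7-methoxy-2,2-diphenyl-1,3-benzodioxol-4-yl)methyl]pent-4-en-1-ol | COc1cc([C@H]([C@H](CC=C)CO)c2c(Br)cc(OC)c3OC(c4ccccc4)(c4ccccc4)Oc23)ccc1OCc1ccccc1
F11 | step 7 | benzyl ether of F10 | COc1cc([C@H]([C@H](CC=C)COCc2ccccc2)c2c(Br)cc(OC)c3OC(c4ccccc4)(c4ccccc4)Oc23)ccc1OCc1ccccc1
F12 | step 7 | (3S,4S)-4-(4-benzyloxy-3-methoxyphenyl)-3-(benzyloxymethyl)-4-(5-bromo-7-methoxy-2,2-diphenyl-1,3-benzodioxol-4-yl)butanal | COc1cc([C@H]([C@H](CC=O)COCc2ccccc2)c2c(Br)cc(OC)c3OC(c4ccccc4)(c4ccccc4)Oc23)ccc1OCc1ccccc1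
F13 | step 7 | (3S,4S)-4-(4-benzyloxy-3-methoxyphenyl)-3-(benzyloxymethyl)-4-(5-bromo-7-methoxy-2,2-diphenyl-1,3-benzodioxol-4-yl)butanoic acid | COc1cc([C@H]([C@H](CC(=O)O)COCc2ccccc2)c2c(Br)cc(OC)c3OC(c4ccccc4)(c4ccccc4)Oc23)ccc1OCc1ccccc1
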